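Everything rests on cutting the C3=C4 alkene of the butenolide (ring A: O1, C2=O, C3 bearing CH2OH, C4–H, C5). The feature exploited is that O1 and the exocyclic Z alkene at C5 are together an enol ester, which can be made before the ring exists. Ring-closing metathesis of a (Z)-2-acyloxy-1,3-diene whose acyl group is a 2-(silyloxymethyl)acrylate then forms C3=C4 and closes the lactone in one operation, with loss of ethene and without touching the enol ester or the lone stereocentre. The precursor comes from Z-selective O-acylation of a vinyl ketone dienolate; the bis-furan dienyl chain is attached afterwards by Julia–Kocienski olefination.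

Key step: step 9

Assumption: the half-ester 1 is purchased as the single (R) enantiomer; it carries the only stereocentre of the target, which is never a reacting centre in the route (the (S) half-ester would reach the same lactone by borane reduction of its acid arm instead).
Remark: the saturated arm carries a tert-butyldimethylsilyl ether, chosen because it survives the acid quench of the vinyl ketone synthesis and can still be removed selectively beside the tert-butyldiphenylsilyl ether.

Step 1
Reactants: 1 (3R)-5-methoxy-3-methyl-5-oxopentanoic acid (methyl hydrogen (R)-3-methylglutarate)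
Product: 3 (4S)-4-methyloxan-2-one, via hydroxy acid 2 (not isolated)
Conditions: LiBHEt3 (3.2 equiv), THF, 0 °C to rt; then 2 M HCl; TsOH (cat.), toluene, 50 °C
Reagents that add atoms: none
Why: Chemoselective hydride reduction of the ester beside the inert lithium carboxylate, then acid-catalysed lactonisation; the stereocentre comes with 1 and does not react, and its descriptor changes from R to S only because reducing the ester arm swaps the CIP ranks of the two arms.

Step 2
Reactants: 3 (4S)-4-methyloxan-2-one
Product: 4 (3S)-5-hydroxy-N-methoxy-N,3-dimethylpentanamide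
Conditions: MeNH(OMe)·HCl, AlMe3, CH2Cl2, 0 °C to rt; aq. potassium sodium tartrate
Reagents that add atoms: N,O-dimethylhydroxylamine hydrochloride, CNOC.Cl
Why: Weinreb aminolysis of the lactone by the dimethylaluminium amide opens the ring at the acyl carbon and frees the primary alcohol, which is silylated at once to forestall relactonisation.

Step 3
Reactants: 4 (3S)-5-hydroxy-N-methoxy-N,3-dimethylpentanamide
Product: 5 (3S)-5-[(tert-butyldimethylsilyl)oxy]-N-methoxy-N,3-dimethylpentanamide
Conditions: TBSCl, imidazole, CH2Cl2, rt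
Reagents that add atoms: tert-butyl(chloro)dimethylsilane, CC(C)(C)[Si](C)(C)Cl
Why: Imidazole-promoted silylation of a primary alcohol gives an ether that withstands the Grignard addition and its acid quench.

Step 4
Reactants: 5 (3S)-5-[(tert-butyldimethylsilyl)oxy]-N-methoxy-N,3-dimethylpentanamide; 6 vinylmagnesium bromide
Product: 7 (5S)-7-[(tert-butyldimethylsilyl)oxy]-5-methylhept-1-en-3-one
Conditions: THF, 0 °C; inverse quench into cold 1 M HCl
Reagents that add atoms: none
Why: Weinreb ketone synthesis, in which the chelated tetrahedral intermediate prevents over-addition; the cold acid quench protonates the released N,O-dimethylhydroxylamine so that it cannot add to the enone.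

Step 5
Reactants: 8 ethyl 2-(hydroxymethyl)prop-2-enoate
Product: 9 ethyl 2-{[(tert-butyldiphenylsilyl)oxy]methyl}prop-2-enoate
Conditions: TBDPSCl, imidazole, DMF, 0 °C to rt
Reagents that add atoms: tert-butyl(chloro)diphenylsilane, CC(C)(C)[Si](Cl)(c1ccccc1)c1ccccc1
Why: Standard silylation of a primary allylic alcohol installs a robust ether that must last until the final step.

Step 6
Reactants: 9 ethyl 2-{[(tert-butyldiphenylsilyl)oxy]methyl}prop-2-enoate
Product: 10 2-{[(tert-butyldiphenylsilyl)oxy]methyl}prop-2-enoic acid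
Conditions: LiOH, THF/H2O, 0 °C to rt; then 1 M HCl to pH 3
Reagents that add atoms: lithium hydroxide, [Li+].[OH-]
Why: Saponification of an unhindered ethyl ester; the silyl ether is stable to cold aqueous hydroxide.

Step 7
Reactants: 10 2-{[(tert-butyldiphenylsilyl)oxy]methyl}prop-2-enoic acid
Product: 11 2-{[(tert-butyldiphenylsilyl)oxy]methyl}prop-2-enoyl chloride
Conditions: (COCl)2, DMF (cat.), CH2Cl2, 0 °C to rt; volatiles removed, used crude
Reagents that add atoms: oxalyl chloride, O=C(Cl)C(=O)Cl
Why: Acid chloride formation through the Vilsmeier-type chloroiminium intermediate, under conditions the tert-butyldiphenylsilyl ether tolerates.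

Step 8
Reactants: 7 (5S)-7-[(tert-butyldimethylsilyl)oxy]-5-methylhept-1-en-3-one; 11 2-{[(tert-butyldiphenylsilyl)oxy]methyl}prop-2-enoyl chloride
Product: 13 (3Z,5S)-7-[(tert-butyldimethylsilyl)oxy]-5-methylhepta-1,3-dien-3-yl 2-{[(tert-butyldiphenylsilyl)oxy]methyl}prop-2-enoate, via potassium dienolate 12 (not isolated)
Conditions: KN(SiMe3)2 (1.05 equiv), THF, −78 °C, 7 added slowly; then 11, −78 to −40 °C
Reagents that add atoms: none
Why: Enolate O-acylation: the vinyl ketone can be deprotonated only at its CH2 group, the potassium enolate in THF should adopt the Z(O) geometry that keeps the branched alkyl group away from the coplanar vinyl group (A(1,3) strain), and a dissociated potassium enolate should react with the hard acyl chloride at oxygen to give the Z enol ester.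

Step 9
Reactants: 13 (3Z,5S)-7-[(tert-butyldimethylsilyl)oxy]-5-methylhepta-1,3-dien-3-yl 2-{[(tert-butyldiphenylsilyl)oxy]methyl}prop-2-enoate
Product: 14 (5Z)-5-{(2S)-4-[(tert-butyldimethylsilyl)oxy]-2-methylbutylidene}-3-{[(tert-butyldiphenylsilyl)oxy]methyl}furan-2(5H)-one
Conditions: second-generation Hoveyda–Grubbs catalyst RuCl2(H2IMes)(=CH-C6H4-2-OiPr) (10 mol %, two portions), toluene (0.002 M), 80 °C, argon sparge
Reagents that add atoms: none
Why: Proposed new method: the ruthenium alkylidene should exchange first onto the only monosubstituted alkene (C1=C2 of the diene) to give the vinylalkylidene Ru=CH–C(OCOR)=CH–, which undergoes intramolecular [2+2] cycloaddition with the 1,1-disubstituted acrylate alkene and cycloreversion, releasing ethene and forming the C3=C4 bond. The closest known reaction type is ring-closing metathesis of allyl 2-substituted acrylates to α-substituted butenolides; here the allylic carbon is the sp2 carbon of an enol ester within a 2-acyloxy-1,3-diene, which has not been shown. Ring A, the five-membered lactone, is closed by ring-closing metathesis between the diene terminus and the acrylate methylene, both CH2 termini leaving as ethene. No stereocentre is formed, and the (S) centre is a spectator. The step needs chemoselectivity among three alkenes and retention of the Z enol ester; the substitution pattern ranks the alkenes (monosubstituted, then 1,1-disubstituted, with the trisubstituted oxygen-bearing enol ester alkene not entering a metallacyclobutane), the saturated silyloxyethyl arm offers no fourth alkene, and high dilution with ethene removal disfavours dimerisation at the diene terminus.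

Step 10
Reactants: 14 (5Z)-5-{(2S)-4-[(tert-butyldimethylsilyl)oxy]-2-methylbutylidene}-3-{[(tert-butyldiphenylsilyl)oxy]methyl}furan-2(5H)-one
Product: 15 (5Z)-3-{[(tert-butyldiphenylsilyl)oxy]methyl}-5-[(2S)-4-hydroxy-2-methylbutylidene]furan-2(5H)-one
Conditions: HF·pyridine, pyridine, THF, 0 °C to rt
Reagents that add atoms: none
Why: Selective fluoride desilylation: the primary tert-butyldimethylsilyl ether is cleaved much faster than the tert-butyldiphenylsilyl ether, and the buffered non-basic medium leaves the enol lactone and the ε-CH stereocentre alone.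

Step 11
Reactants: 15 (5Z)-3-{[(tert-butyldiphenylsilyl)oxy]methyl}-5-[(2S)-4-hydroxy-2-methylbutylidene]furan-2(5H)-one
Product: 16 (3S)-4-[(2Z)-4-{[(tert-butyldiphenylsilyl)oxy]methyl}-5-oxofuran-2(5H)-ylidene]-3-methylbutanal
Conditions: Dess–Martin periodinane, CH2Cl2, 0 °C to rt
Reagents that add atoms: none
Why: Dess–Martin oxidation of a primary alcohol to the aldehyde under neutral, non-epimerising conditions.

Step 12
Reactants: 17 3,4-dibromofuran; 18 furan-3-carbaldehyde
Product: 20 (4-bromofuran-3-yl)(furan-3-yl)methanol (racemic), via (4-bromofuran-3-yl)lithium 19 (not isolated)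
Conditions: n-BuLi (1.0 equiv), Et2O, −78 °C; then 18, −78 °C; aq. NH4Cl
Reagents that add atoms: none
Why: Bromine–lithium exchange of one C–Br bond at −78 °C, where the 3-lithiofuran does not isomerise, followed by 1,2-addition to the aldehyde.

Step 13
Reactants: 20 (4-bromofuran-3-yl)(furan-3-yl)methanol
Product: 21 3-bromo-4-(furan-3-ylmethyl)furan
Conditions: Et3SiH (3 equiv), CF3CO2H, CH2Cl2, −20 to 0 °C
Reagents that add atoms: none
Why: Ionic hydrogenation: acid ionises the doubly furyl-stabilised carbinol and the cation is trapped by hydride from the excess silane, which should outpace Friedel–Crafts oligomerisation at low temperature.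

Step 14
Reactants: 21 3-bromo-4-(furan-3-ylmethyl)furan; 22 5-bromo-2-methylpent-2-ene
Product: 24 3-(furan-3-ylmethyl)-4-(4-methylpent-3-en-1-yl)furan, via (4-methylpent-3-en-1-yl)magnesium bromide 23 (not isolated)
Conditions: 22, Mg, THF, rt; then 21, Ni(dppp)Cl2 (5 mol %), Et2O/THF, reflux
Reagents that add atoms: none
Why: Kumada–Corriu cross-coupling of a heteroaryl bromide with a primary alkyl Grignard reagent, the bidentate phosphine suppressing β-hydride elimination.

Step 15
Reactants: 24 3-(furan-3-ylmethyl)-4-(4-methylpent-3-en-1-yl)furan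
Product: 25 (2E)-5-[4-(furan-3-ylmethyl)furan-3-yl]-2-methylpent-2-en-1-ol
Conditions: SeO2 (cat.), t-BuOOH, CH2Cl2, 0 °C to rt
Reagents that add atoms: selenium dioxide, O=[Se]=O; tert-butyl hydroperoxide, CC(C)(C)OO
Why: Selenium dioxide allylic oxidation (ene reaction, then [2,3]-sigmatropic shift) oxidises a methyl group on the more substituted alkene carbon and delivers the E allylic alcohol, so setting the 6E alkene of the target, while the furans are less nucleophilic than the trisubstituted alkene towards this reagent.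

Step 16
Reactants: 25 (2E)-5-[4-(furan-3-ylmethyl)furan-3-yl]-2-methylpent-2-en-1-ol
Product: 26 5-({(2E)-5-[4-(furan-3-ylmethyl)furan-3-yl]-2-methylpent-2-en-1-yl}sulfanyl)-1-phenyl-1H-tetrazole
Conditions: 1-phenyl-1H-tetrazole-5-thiol, PPh3, DIAD, THF, 0 °C to rt
Reagents that add atoms: 1-phenyl-1H-tetrazole-5-thiol, Sc1nnnn1-c1ccccc1
Why: Mitsunobu thioetherification of a primary allylic alcohol by direct SN2 displacement, without allylic transposition or loss of alkene geometry.

Step 17
Reactants: 26 5-({(2E)-5-[4-(furan-3-ylmethyl)furan-3-yl]-2-methylpent-2-en-1-yl}sulfanyl)-1-phenyl-1H-tetrazole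
Product: 27 5-({(2E)-5-[4-(furan-3-ylmethyl)furan-3-yl]-2-methylpent-2-en-1-yl}sulfonyl)-1-phenyl-1H-tetrazole
Conditions: (NH4)6Mo7O24·4H2O (cat.), 30% H2O2, EtOH, 0 °C to rt
Reagents that add atoms: hydrogen peroxide, OO
Why: Molybdate-catalysed sulfide-to-sulfone oxidation by an electrophilic peroxo species that generally spares trisubstituted alkenes, and 3-alkylfurans are less reactive still towards such oxygen donors.

Step 18
Reactants: 27 5-({(2E)-5-[4-(furan-3-ylmethyl)furan-3-yl]-2-methylpent-2-en-1-yl}sulfonyl)-1-phenyl-1H-tetrazole; 16 (3S)-4-[(2Z)-4-{[(tert-butyldiphenylsilyl)oxy]methyl}-5-oxofuran-2(5H)-ylidene]-3-methylbutanal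
Product: 29 (5Z)-3-{[(tert-butyldiphenylsilyl)oxy]methyl}-5-{(2S,4E,6E)-9-[4-(furan-3-ylmethyl)furan-3-yl]-2,6-dimethylnona-4,6-dien-1-ylidene}furan-2(5H)-one, via potassium sulfonyl carbanion 28 (not isolated)
Conditions: 27 (1.2 equiv), KN(SiMe3)2 (1.15 equiv), 18-crown-6, THF, −78 °C; then 16, −78 to −20 °C; aq. NH4Cl
Reagents that add atoms: none
Why: Julia–Kocienski olefination (carbanion addition to the aldehyde, Smiles rearrangement, loss of SO2 and the tetrazolyl oxide) in which an α-unbranched aldehyde and a crown-ether-separated potassium ion should favour the 4E alkene, while premetalation with a slight deficit of base keeps free base away from the ε-CH stereocentre.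

Step 19
Reactants: 29 (5Z)-3-{[(tert-butyldiphenylsilyl)oxy]methyl}-5-{(2S,4E,6E)-9-[4-(furan-3-ylmethyl)furan-3-yl]-2,6-dimethylnona-4,6-dien-1-ylidene}furan-2(5H)-one
Product: 30 (5Z)-5-{(2S,4E,6E)-9-[4-(furan-3-ylmethyl)furan-3-yl]-2,6-dimethylnona-4,6-dien-1-ylidene}-3-(hydroxymethyl)furan-2(5H)-one
Conditions: HF·pyridine, pyridine, THF, rt
Reagents that add atoms: none
Why: Buffered fluoride cleavage of the silyl ether in a slightly acidic medium, which avoids deprotonation at the ε-CH of the alkylidene butenolide and should not harm the furans or the triene.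

Compound list
1 | (3R)-5-methoxy-3-methyl-5-oxopentanoic acid | COC(=O)C[C@H](C)CC(=O)O | starting material
2 | (3S)-5-hydroxy-3-methylpentanoic acid | OCC[C@H](C)CC(=O)O | intermediate (not isolated)
3 | (4S)-4-methyloxan-2-one | O=C1C[C@@H](C)CCO1 | intermediate
4 | (3S)-5-hydroxy-N-methoxy-N,3-dimethylpentanamide | CON(C)C(=O)C[C@@H](C)CCO | intermediate
5 | (3S)-5-[(tert-butyldimethylsilyl)oxy]-N-methoxy-N,3-dimethylpentanamide | CON(C)C(=O)C[C@@H](C)CCO[Si](C)(C)C(C)(C)C | intermediate
6 | vinylmagnesium bromide | C=C[Mg]Br | starting material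
7 | (5S)-7-[(tert-butyldimethylsilyl)oxy]-5-methylhept-1-en-3-one | C=CC(=O)C[C@@H](C)CCO[Si](C)(C)C(C)(C)C | intermediate
8 | ethyl 2-(hydroxymethyl)prop-2-enoate | C=C(CO)C(=O)OCC | starting material
9 | ethyl 2-{[(tert-butyldiphenylsilyl)oxy]methyl}prop-2-enoate | C=C(CO[Si](c1ccccc1)(c1ccccc1)C(C)(C)C)C(=O)OCC | intermediate
10 | 2-{[(tert-butyldiphenylsilyl)oxy]methyl}prop-2-enoic acid | C=C(CO[Si](c1ccccc1)(c1ccccc1)C(C)(C)C)C(=O)O | intermediate
11 | 2-{[(tert-butyldiphenylsilyl)oxy]methyl}prop-2-enoyl chloride | C=C(CO[Si](c1ccccc1)(c1ccccc1)C(C)(C)C)C(=O)Cl | intermediate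
12 | potassium (3Z,5S)-7-[(tert-butyldimethylsilyl)oxy]-5-methylhepta-1,3-dien-3-olate | C=CC(/[O-])=C/[C@@H](C)CCO[Si](C)(C)C(C)(C)C.[K+] | intermediate (not isolated)
13 | (3Z,5S)-7-[(tert-butyldimethylsilyl)oxy]-5-methylhepta-1,3-dien-3-yl 2-{[(tert-butyldiphenylsilyl)oxy]methyl}prop-2-enoate | C=CC(/OC(=O)C(=C)CO[Si](c1ccccc1)(c1ccccc1)C(C)(C)C)=C/[C@@H](C)CCO[Si](C)(C)C(C)(C)C | intermediate
14 | (5Z)-5-{(2S)-4-[(tert-butyldimethylsilyl)oxy]-2-methylbutylidene}-3-{[(tert-butyldiphenylsilyl)oxy]methyl}furan-2(5H)-one | CC(C)(C)[Si](C)(C)OCC[C@H](C)/C=C1/C=C(CO[Si](c2ccccc2)(c2ccccc2)C(C)(C)C)C(=O)O1 | intermediate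
15 | (5Z)-3-{[(tert-butyldiphenylsilyl)oxy]methyl}-5-[(2S)-4-hydroxy-2-methylbutylidene]furan-2(5H)-one | OCC[C@H](C)/C=C1/C=C(CO[Si](c2ccccc2)(c2ccccc2)C(C)(C)C)C(=O)O1 | intermediate
16 | (3S)-4-[(2Z)-4-{[(tert-butyldiphenylsilyl)oxy]methyl}-5-oxofuran-2(5H)-ylidene]-3-methylbutanal | O=CC[C@H](C)/C=C1/C=C(CO[Si](c2ccccc2)(c2ccccc2)C(C)(C)C)C(=O)O1 | intermediate
17 | 3,4-dibromofuran | Brc1cocc1Br | starting material
18 | furan-3-carbaldehyde | O=Cc1ccoc1 | starting material
19 | (4-bromofuran-3-yl)lithium | [Li]c1cocc1Br | intermediate (not isolated)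
20 | (4-bromofuran-3-yl)(furan-3-yl)methanol (racemic) | OC(c1ccoc1)c1cocc1Br | intermediate
21 | 3-bromo-4-(furan-3-ylmethyl)furan | Brc1cocc1Cc1ccoc1 | intermediate
22 | 5-bromo-2-methylpent-2-ene | CC(C)=CCCBr | starting material
23 | (4-methylpent-3-en-1-yl)magnesium bromide | CC(C)=CCC[Mg]Br | intermediate (not isolated)
24 | 3-(furan-3-ylmethyl)-4-(4-methylpent-3-en-1-yl)furan | CC(C)=CCCc1cocc1Cc1ccoc1 | intermediate
25 | (2E)-5-[4-(furan-3-ylmethyl)furan-3-yl]-2-methylpent-2-en-1-ol | C/C(CO)=C\CCc1cocc1Cc1ccoc1 | intermediate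
26 | 5-({(2E)-5-[4-(furan-3-ylmethyl)furan-3-yl]-2-methylpent-2-en-1-yl}sulfanyl)-1-phenyl-1H-tetrazole | C/C(CSc1nnnn1-c1ccccc1)=C\CCc1cocc1Cc1ccoc1 | intermediate
27 | 5-({(2E)-5-[4-(furan-3-ylmethyl)furan-3-yl]-2-methylpent-2-en-1-yl}sulfonyl)-1-phenyl-1H-tetrazole | C/C(CS(=O)(=O)c1nnnn1-c1ccccc1)=C\CCc1cocc1Cc1ccoc1 | intermediate
28 | potassium salt of the α-sulfonyl carbanion of 27 | C/C([CH-]S(=O)(=O)c1nnnn1-c1ccccc1)=C\CCc1cocc1Cc1ccoc1.[K+] | intermediate (not isolated)
29 | (5Z)-3-{[(tert-butyldiphenylsilyl)oxy]methyl}-5-{(2S,4E,6E)-9-[4-(furan-3-ylmethyl)furan-3-yl]-2,6-dimethylnona-4,6-dien-1-ylidene}furan-2(5H)-one | CC(/C=C/C[C@H](C)/C=C1/C=C(CO[Si](c2ccccc2)(c2ccccc2)C(C)(C)C)C(=O)O1)=C\CCc1cocc1Cc1ccoc1 | intermediate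
30 | (5Z)-5-{(2S,4E,6E)-9-[4-(furan-3-ylmethyl)furan-3-yl]-2,6-dimethylnona-4,6-dien-1-ylidene}-3-(hydroxymethyl)furan-2(5H)-one | CC(/C=C/C[C@H](C)/C=C1/C=C(CO)C(=O)O1)=C\CCc1cocc1Cc1ccoc1 | target

Total step count: 19.
Longest linear sequence: 10 steps (steps 1, 2, 3, 4, 8, 9, 10, 11, 18, 19).

Steps most likely to fail

1. Step 9 (ring-closing metathesis, the proposed new method). What may go wrong: after loading on the diene terminus the catalyst may rest as a conjugated, possibly carbonyl-chelated vinylalkylidene, so that closure onto the hindered, electron-poor 1,1-disubstituted alkene is outrun by dimerisation at the diene terminus and by catalyst decay. Fallback (known chemistry; sets out from 7, returns at 14): ketone 7 would be reduced under Luche conditions (NaBH4, CeCl3·7H2O, MeOH, −40 °C) to the allylic alcohol F1, either carbinol epimer being usable, and esterified with acid 10 (DCC, DMAP, CH2Cl2) to the allyl acrylate F2. The established ring-closing metathesis of an allyl 2-substituted acrylate (second-generation Grubbs catalyst RuCl2(H2IMes)(PCy3)(=CHPh), CH2Cl2, reflux) would then give the 5-alkylbutenolide F3. Its γ-CH would be oxidised in two stages, through the 2-silyloxyfuran F4 (i-Pr3SiOTf, Et3N, CH2Cl2, 0 °C) and dimethyldioxirane oxidation to the 5-hydroxybutenolide F5. Dehydration (MsCl, Et3N, CH2Cl2, 0 °C), for which only the exocyclic CH2 offers a β-hydrogen, should deliver the more stable Z alkylidene butenolide 14.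

2. Step 8 (enolisation and O-acylation). What may go wrong: incomplete control of enolate geometry, acylation at carbon instead of oxygen, and Michael self-condensation of the vinyl ketone during enolisation. Fallback (sets out from 7, returns at 13): 7 would be silylated under equilibrating conditions (Me3SiOTf, Et3N, Et2O, 0 °C) to the thermodynamically preferred Z silyl dienol ether F6, which can be purified and its geometry checked. Copper monochloride (CuCl)-mediated O-acylation of this neutral silyl enol ether with acid chloride 11 in 1,3-dimethylimidazolidin-2-one, a stereoretentive enol ester synthesis that avoids a free alkali enolate, would then give 13.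

3. Step 18 (Julia–Kocienski olefination). What may go wrong: proton transfer from the ε-CH(CH3) of the alkylidene butenolide to the sulfonyl carbanion (the conjugate base would be an aromatic 2-oxidofuran), eroding the stereocentre, together with incomplete E selectivity at the new alkene. Fallback (sets out from 16 and 21, returns at 29): aldehyde 16 would undergo Takai iodo-olefination (CrCl2, CHI3, THF, 0 °C) to the E vinyl iodide F7. Bromide 21 would be coupled (Ni(dppp)Cl2, THF) with pent-3-yn-1-ylmagnesium bromide F8, prepared from 5-bromopent-2-yne and Mg, to the internal alkyne F9. Hydrozirconation of F9 with Cp2Zr(H)Cl (THF, 40 °C, slight excess so that the regioisomers equilibrate towards zirconium on the methyl-bearing carbon) would give the alkenylzirconocene chloride F10, used without isolation. Negishi coupling of F10 with F7 (Pd(PPh3)4, ZnCl2, THF, rt), a neutral process with retention at both alkenes, would give 29.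

Further compounds
F1 | step 9 | (5S)-7-[(tert-butyldimethylsilyl)oxy]-5-methylhept-1-en-3-ol (both C3 epimers) | C=CC(O)C[C@@H](C)CCO[Si](C)(C)C(C)(C)C
F2 | step 9 | (5S)-7-[(tert-butyldimethylsilyl)oxy]-5-methylhept-1-en-3-yl 2-{[(tert-butyldiphenylsilyl)oxy]methyl}prop-2-enoate | C=CC(OC(=O)C(=C)CO[Si](c1ccccc1)(c1ccccc1)C(C)(C)C)C[C@@H](C)CCO[Si](C)(C)C(C)(C)C
F3 | step 9 | 5-{(2S)-4-[(tert-butyldimethylsilyl)oxy]-2-methylbutyl}-3-{[(tert-butyldiphenylsilyl)oxy]methyl}furan-2(5H)-one | CC(C)(C)[Si](C)(C)OCC[C@H](C)CC1C=C(CO[Si](c2ccccc2)(c2ccccc2)C(C)(C)C)C(=O)O1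
F4 | step 9 | [(5-{(2S)-4-[(tert-butyldimethylsilyl)oxy]-2-methylbutyl}-3-{[(tert-butyldiphenylsilyl)oxy]methyl}furan-2-yl)oxy]tri(propan-2-yl)silane | CC(C)(C)[Si](C)(C)OCC[C@H](C)Cc1cc(CO[Si](c2ccccc2)(c2ccccc2)C(C)(C)C)c(O[Si](C(C)C)(C(C)C)C(C)C)o1
F5 | step 9 | 5-{(2S)-4-[(tert-butyldimethylsilyl)oxy]-2-methylbutyl}-3-{[(tert-butyldiphenylsilyl)oxy]methyl}-5-hydroxyfuran-2(5H)-one | CC(C)(C)[Si](C)(C)OCC[C@H](C)CC1(O)C=C(CO[Si](c2ccccc2)(c2ccccc2)C(C)(C)C)C(=O)O1
F6 | step 8 | {[(3Z,5S)-7-[(tert-butyldimethylsilyl)oxy]-5-methylhepta-1,3-dien-3-yl]oxy}trimethylsilane | C=CC(/O[Si](C)(C)C)=C/[C@@H](C)CCO[Si](C)(C)C(C)(C)C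
F7 | step 18 | (5Z)-3-{[(tert-butyldiphenylsilyl)oxy]methyl}-5-[(2S,4E)-5-iodo-2-methylpent-4-en-1-ylidene]furan-2(5H)-one | I/C=C/C[C@H](C)/C=C1/C=C(CO[Si](c2ccccc2)(c2ccccc2)C(C)(C)C)C(=O)O1
F8 | step 18 | pent-3-yn-1-ylmagnesium bromide | CC#CCC[Mg]Br
F9 | step 18 | 3-(furan-3-ylmethyl)-4-(pent-3-yn-1-yl)furan | CC#CCCc1cocc1Cc1ccoc1
F10 | step 18 | chlorobis(cyclopentadienyl){(2E)-5-[4-(furan-3-ylmethyl)furan-3-yl]pent-2-en-2-yl}zirconium | C/C(=C\CCc1cocc1Cc1ccoc1)[Zr](Cl)(C1C=CC=C1)C1C=CC=C1
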